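**Strategy.** Numbering the seven-membered carbocycle from C1 (lactone O–CH) through C2 (ring-fusion CH) to C7 (isovalerate CH), the ring divides into a fully oxygenated three-carbon unit (C6, C7, C1) and a four-carbon unit (C2–C5, oxygen at C4). A dirhodium-catalysed asymmetric (4+3) reaction joins them: the carbenoid from a γ-acetoxy siloxyvinyldiazoacetate cyclopropanates the enol-silane bond C4=C5 of a (2Z,4E)-2-siloxydienyne, and the cis-divinylcyclopropane undergoes Cope rearrangement. One operation forms C5–C6 and C1–C2, sets C1, C2 and C5 (all cis) and delivers every ring carbon at a usable oxidation level. The C2 alkyne later gives the α-methylene lactone by cyclocarbonylation; hydroxyl-directed oxidation and reductions set C6, C7 and C4.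

Key step: step 6

Remark on numbering: C1 = lactone O–CH, C2 = ring-fusion CH, C3 = CH2, C4 = CHOH, C5 = CHCH3, C6 = C(OH)(acyl), C7 = CH–O-isovalerate. The "lower face" is the face of the lactone oxygen (C1–O, C2–C, C5–CH3 and C6–OH lie on it; C4–OH, the C6 acyl carbon and C7–O lie on the upper face).

Remark on the catalyst: Rh2(PTAD)4 is used as the enantiomer that delivers the drawn configuration of 10.

**Route**

Step 1
Reactants: 1 methyl 4-chloro-3-oxobutanoate
Product: 2 methyl 4-acetoxy-3-oxobutanoate
Conditions: KOAc, DMF, 23 °C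
Reagents that add atoms: potassium acetate CC(=O)[O-].[K+]
Why: SN2 displacement of the activated primary α-chloro ketone by carboxylate (ester formation by carboxylate alkylation), the weakly basic acetate limiting enolate self-condensation.

Step 2
Reactants: 2 methyl 4-acetoxy-3-oxobutanoate
Product: 3 methyl 4-acetoxy-2-diazo-3-oxobutanoate
Conditions: p-ABSA, Et3N, MeCN, 0 → 23 °C
Reagents that add atoms: 4-acetamidobenzenesulfonyl azide CC(=O)Nc1ccc(cc1)S(=O)(=O)N=[N+]=[N-]
Why: Regitz diazo transfer to the active methylene of the β-keto ester.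

Step 3
Reactants: 3 methyl 4-acetoxy-2-diazo-3-oxobutanoate
Product: 4 methyl (Z)-4-acetoxy-3-(tert-butyldimethylsilyloxy)-2-diazobut-3-enoate
Conditions: TBSOTf, Et3N, CH2Cl2, 0 °C
Reagents that add atoms: tert-butyldimethylsilyl trifluoromethanesulfonate CC(C)(C)[Si](C)(C)OS(=O)(=O)C(F)(F)F
Why: Soft enolisation (silyl triflate/amine) at the only enolisable position gives the enol silane; the Z isomer (acetoxy cis to O–Si, trans to the diazo carbon) should form because the other isomer suffers allylic strain with the diazo ester, as is general for γ-substituted enoldiazoacetates.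

Step 4
Reactants: 5 3-(trimethylsilyl)prop-2-ynal; 6 diethyl (2-oxobutyl)phosphonate
Product: 7 (E)-7-(trimethylsilyl)hept-4-en-6-yn-3-one
Conditions: LiCl, iPr2NEt, MeCN, 23 °C
Reagents that add atoms: none
Why: Horner–Wadsworth–Emmons olefination under Masamune–Roush conditions; the stabilised keto-phosphonate gives the (E)-enone and the mild base spares the ynal and the alkynylsilane.

Step 5
Reactants: 7 (E)-7-(trimethylsilyl)hept-4-en-6-yn-3-one
Product: 8 triethyl{[(2Z,4E)-7-(trimethylsilyl)hepta-2,4-dien-6-yn-3-yl]oxy}silane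
Conditions: TESOTf, Et3N, Et2O, −78 → 0 °C
Reagents that add atoms: triethylsilyl trifluoromethanesulfonate CC[Si](CC)(CC)OS(=O)(=O)C(F)(F)F
Why: Soft enolisation at the only α-carbon that bears hydrogen gives the cross-conjugated 2-siloxydiene, the (Z)-enol silane (methyl cis to O–Si) being the usual outcome for ethyl ketones under silyl triflate/amine conditions.

Step 6
Reactants: 4 methyl (Z)-4-acetoxy-3-(tert-butyldimethylsilyloxy)-2-diazobut-3-enoate; 8 triethyl{[(2Z,4E)-7-(trimethylsilyl)hepta-2,4-dien-6-yn-3-yl]oxy}silane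
Product: 10 cycloheptadiene ester (C1–OAc; C2–C≡C–SiMe3; C3=C4–OSiEt3; C5–CH3; C6(CO2Me)=C7–OTBS; C1/C2/C5 substituents all on the lower face), via cis-divinylcyclopropane 9 (not isolated)
Conditions: Rh2(PTAD)4 (1 mol %; whichever enantiomer leads to 10), hexanes, slow addition of 4 to 8 (2 equiv), −20 → 23 °C, then 50 °C
Reagents that add atoms: none
Why: The catalyst (dirhodium tetrakis[(1-adamantyl)(N-phthalimido)acetate]) converts 4 into a donor/acceptor rhodium vinylcarbenoid whose carbene carbon (C6) adds to the most electron-rich π bond of 8, the silyl enol ether C4=C5, giving cis-divinylcyclopropane 9 (bond C5–C6 plus a temporary bond C4–C6); 9 then undergoes a [3,3]-sigmatropic (Cope) rearrangement through the boat transition state, which breaks C4–C6 and forms C1–C2. The closest known reaction type is the tandem cyclopropanation/Cope rearrangement, the established formal (4+3) cycloaddition of vinylcarbenoids with dienes, which includes 2-siloxydienes and siloxyvinyldiazoacetates under this catalyst family. The three-membered ring is closed by stereospecific carbene addition to the alkene, the seven-membered ring by the suprafacial sigmatropic shift that opens the cyclopropane. The chiral catalyst fixes the face of the enol silane that is attacked and hence C5; C2 and C1 follow from the boat geometry, in which the E-alkynyl group at C2, the acetoxy group at C1 (trans to C6 on the enol double bond) and the methyl group (cis to O–Si in the Z-enol silane, hence anti to both vinyl groups) all end up on one face. The step needs site selectivity for C4=C5 over the trans C2=C3 bond, the silyl-capped alkyne and allylic C–H bonds, which the nucleophilicity of the enol silane, the inertness of trans-alkenes and internal alkynes toward such carbenoids and the modest size of the triethylsilyl group should secure; it also needs the cis-divinyl arrangement, which is the normal diastereoselectivity (alkene substituent cis to the donor vinyl group).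

Step 7
Reactants: 10 cycloheptadiene ester
Product: 11 diol (C1–OH; C6–CH2OH; both enol silanes retained)
Conditions: iBu2AlH (5 equiv), CH2Cl2, −78 °C; aq. potassium sodium tartrate
Reagents that add atoms: none
Why: Diisobutylaluminium hydride reduces the vinylogous-carbonate ester 1,2 to the allylic alcohol and cleaves the acetate at −78 °C, while enol silanes and the alkynylsilane are inert; no stereocentre is touched.

Step 8
Reactants: 11 diol
Product: 12 primary TBS ether (C6–CH2OTBS; C1–OH free)
Conditions: TBSCl, imidazole, CH2Cl2, −20 °C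
Reagents that add atoms: tert-butyldimethylsilyl chloride CC(C)(C)[Si](C)(C)Cl
Why: Steric differentiation lets the primary hydroxyl be silylated in preference to the hindered secondary C1 hydroxyl.

Step 9
Reactants: 12 primary TBS ether
Product: 14 α-silyloxy ketone (C6–OTBS lower face; C6–CH2OTBS upper face; C7 ketone; C1–OH free), via silyloxy epoxide 13 (not isolated)
Conditions: VO(acac)2 (5 mol %), tBuOOH (1.1 equiv), CH2Cl2, −20 → 0 °C
Reagents that add atoms: tert-butyl hydroperoxide CC(C)(C)OO
Why: Hydroxyl-directed vanadium-catalysed epoxidation of the allylic alcohol (C1–OH, C6=C7) should deliver oxygen syn to the C1 hydroxyl, i.e. to the lower face, as is usual for cyclic allylic alcohols of this ring size; epoxide 13 then opens with 1,4-silyl shift (Rubottom oxidation), which sets C6, and one equivalent of oxidant should leave the only homoallylic C3=C4 enol silane untouched.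

Step 10
Reactants: 14 α-silyloxy ketone
Product: 16 diol ketone (C1–OH; C7–OH upper face; C4 ketone), via C7-carbinol enol silane 15 (not isolated)
Conditions: Me4NBH(OAc)3, MeCN/AcOH, −35 °C; quench; then AcOH/THF/H2O, 23 °C
Reagents that add atoms: none
Why: Evans–Saksena-type hydroxyl-directed reduction: the acetoxyborohydride bound to the C1 oxygen delivers hydride to the lower face of the adjacent ketone, giving C7–OH on the upper face (trans to C1–OH); the aqueous acid then hydrolyses the triethylsilyl enol ether by protonation at C3, leaving C5 untouched.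

Step 11
Reactants: 16 diol ketone
Product: 17 terminal alkyne (C2–C≡CH)
Conditions: AgNO3 (10 mol %), CH2Cl2/MeOH/H2O, 23 °C
Reagents that add atoms: none
Why: Silver-catalysed protodesilylation of the alkynylsilane is neutral, so the silyl ethers and the base-sensitive β-silyloxy ketone should survive.

Step 12
Reactants: 17 terminal alkyne
Product: 18 cis-fused α-methylene-γ-butyrolactone (C7–OH free; C4 ketone)
Conditions: PdCl2 (10 mol %), thiourea, CO (1 atm), acetone, 50 °C
Reagents that add atoms: carbon monoxide [C-]#[O+]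
Why: Palladium-catalysed cyclocarbonylation of a homopropargylic alcohol: the alkoxycarbonyl–palladium species formed at the C1 oxygen adds syn across the C2 alkyne (5-exo-dig) and protonolysis gives the α-methylene lactone; the cis C1–OH/C2-alkynyl relationship gives the cis fusion, and the trans-disposed C7–OH cannot reach the alkyne.

Step 13
Reactants: 18 cis-fused α-methylene-γ-butyrolactone
Product: 19 C7 isovalerate
Conditions: isovaleric anhydride, DMAP, Et3N, CH2Cl2, 40 °C
Reagents that add atoms: 3-methylbutanoic anhydride CC(C)CC(=O)OC(=O)CC(C)C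
Why: DMAP-catalysed acylation of the only free hydroxyl (C6–O and the primary oxygen are silylated; C4 is still a ketone); the hindered carbinol may need the warm, concentrated conditions given.

Step 14
Reactants: 19 C7 isovalerate
Product: 20 diol (C6–OH; C6–CH2OH; C4 ketone)
Conditions: HF·pyridine, THF/pyridine, 0 → 23 °C
Reagents that add atoms: none
Why: Fluoride cleavage of both silyl ethers under weakly acidic buffering should avoid retro-aldol cleavage of the β-hydroxy ketone and acyl migration.

Step 15
Reactants: 20 diol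
Product: 21 α-hydroxy aldehyde (C6–CHO)
Conditions: Dess–Martin periodinane, NaHCO3, CH2Cl2, 0 °C
Reagents that add atoms: none
Why: Dess–Martin oxidation of the only oxidisable (primary) alcohol; because C4 is still a ketone, no secondary alcohol competes and no lactol can form with a C4 hydroxyl.

Step 16
Reactants: 21 α-hydroxy aldehyde; 22 (Z)-1-bromoprop-1-ene
Product: 23 (Z)-allylic alcohol (C6–CH(OH)–CH=CH–CH3; carbinol epimers)
Conditions: CrCl2, NiCl2 (2 mol %), DMF, 23 °C
Reagents that add atoms: none
Why: Nozaki–Hiyama–Kishi coupling: the alkenylchromium species adds chemoselectively to the aldehyde in the presence of ketone, lactone and ester, with retention of the Z geometry; the new carbinol centre forms as a mixture and is removed in step 18.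

Step 17
Reactants: 23 (Z)-allylic alcohol
Product: 24 triol (C4–OH upper face)
Conditions: Me4NBH(OAc)3, MeCN/AcOH, −20 °C
Reagents that add atoms: none
Why: Evans–Saksena reduction: the tertiary C6–OH on the lower face delivers hydride to C4 through a six-membered transition state, giving the 1,3-anti diol (C4–OH on the upper face, trans to C5–CH3); esters and the lactone are inert.

Step 18
Reactants: 24 triol
Product: 25 CNP0186412.2 (target)
Conditions: MnO2, CH2Cl2, 23 °C
Reagents that add atoms: none
Why: Chemoselective MnO2 oxidation of the allylic alcohol to the (Z)-enone under neutral heterogeneous conditions; the saturated secondary C4–OH and the tertiary C6–OH are not expected to be oxidised.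

**Compound list**

1 | methyl 4-chloro-3-oxobutanoate | COC(=O)CC(=O)CCl | starting material
2 | methyl 4-acetoxy-3-oxobutanoate | COC(=O)CC(=O)COC(C)=O | intermediate
3 | methyl 4-acetoxy-2-diazo-3-oxobutanoate | COC(=O)C(=[N+]=[N-])C(=O)COC(C)=O | intermediate
4 | methyl (Z)-4-acetoxy-3-(tert-butyldimethylsilyloxy)-2-diazobut-3-enoate | COC(=O)C(=[N+]=[N-])/C(O[Si](C)(C)C(C)(C)C)=C/OC(C)=O | intermediate
5 | 3-(trimethylsilyl)prop-2-ynal | C[Si](C)(C)C#CC=O | starting material
6 | diethyl (2-oxobutyl)phosphonate | CCC(=O)CP(=O)(OCC)OCC | starting material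
7 | (E)-7-(trimethylsilyl)hept-4-en-6-yn-3-one | CCC(=O)/C=C/C#C[Si](C)(C)C | intermediate
8 | triethyl{[(2Z,4E)-7-(trimethylsilyl)hepta-2,4-dien-6-yn-3-yl]oxy}silane | C/C=C(O[Si](CC)(CC)CC)/C=C/C#C[Si](C)(C)C | intermediate
9 | cis-divinylcyclopropane: methyl 1-[(Z)-2-acetoxy-1-(TBS-oxy)vinyl]-3-methyl-2-(triethylsilyloxy)-2-[(E)-4-(trimethylsilyl)but-1-en-3-ynyl]cyclopropane-1-carboxylate, the two alkenyl groups cis, methyl trans to both | COC(=O)[C@@]1(/C(O[Si](C)(C)C(C)(C)C)=C/OC(C)=O)[C@@H](C)[C@]1(O[Si](CC)(CC)CC)/C=C/C#C[Si](C)(C)C | intermediate (not isolated)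
10 | methyl 1-acetoxy-7-(TBS-oxy)-4-(triethylsilyloxy)-5-methyl-2-[(trimethylsilyl)ethynyl]cyclohepta-3,6-diene-6-carboxylate, C1/C2/C5 substituents all cis (lower face) | CC(=O)O[C@@H]1[C@H](C#C[Si](C)(C)C)C=C(O[Si](CC)(CC)CC)[C@H](C)C(C(=O)OC)=C1O[Si](C)(C)C(C)(C)C | intermediate
11 | diol: as 10 with C1–OH and C6–CH2OH | O[C@@H]1[C@H](C#C[Si](C)(C)C)C=C(O[Si](CC)(CC)CC)[C@H](C)C(CO)=C1O[Si](C)(C)C(C)(C)C | intermediate
12 | primary TBS ether: as 11 with C6–CH2OTBS | O[C@@H]1[C@H](C#C[Si](C)(C)C)C=C(O[Si](CC)(CC)CC)[C@H](C)C(CO[Si](C)(C)C(C)(C)C)=C1O[Si](C)(C)C(C)(C)C | intermediate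
13 | silyloxy epoxide: C6–C7 epoxide of 12, oxygen on the lower face | O[C@@H]1[C@H](C#C[Si](C)(C)C)C=C(O[Si](CC)(CC)CC)[C@H](C)[C@]2(CO[Si](C)(C)C(C)(C)C)O[C@]12O[Si](C)(C)C(C)(C)C | intermediate (not isolated)
14 | α-silyloxy ketone: C7 ketone, C6–OTBS (lower face), C6–CH2OTBS (upper face), C1–OH, C3=C4–OSiEt3 | O[C@@H]1[C@H](C#C[Si](C)(C)C)C=C(O[Si](CC)(CC)CC)[C@H](C)[C@@](O[Si](C)(C)C(C)(C)C)(CO[Si](C)(C)C(C)(C)C)C1=O | intermediate
15 | C7-carbinol enol silane: as 14 with C7–OH (upper face) | O[C@@H]1[C@H](C#C[Si](C)(C)C)C=C(O[Si](CC)(CC)CC)[C@H](C)[C@@](O[Si](C)(C)C(C)(C)C)(CO[Si](C)(C)C(C)(C)C)[C@H]1O | intermediate (not isolated)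
16 | diol ketone: C1–OH, C7–OH, C4 ketone, C2–C≡C–SiMe3 | O[C@@H]1[C@H](C#C[Si](C)(C)C)CC(=O)[C@H](C)[C@@](O[Si](C)(C)C(C)(C)C)(CO[Si](C)(C)C(C)(C)C)[C@H]1O | intermediate
17 | terminal alkyne: as 16 with C2–C≡CH | O[C@@H]1[C@H](C#C)CC(=O)[C@H](C)[C@@](O[Si](C)(C)C(C)(C)C)(CO[Si](C)(C)C(C)(C)C)[C@H]1O | intermediate
18 | cis-fused α-methylene-γ-butyrolactone with C7–OH, C4 ketone, C6–OTBS, C6–CH2OTBS | C=C1C(=O)O[C@@H]2[C@H]1CC(=O)[C@H](C)[C@@](O[Si](C)(C)C(C)(C)C)(CO[Si](C)(C)C(C)(C)C)[C@H]2O | intermediate
19 | C7 3-methylbutanoate of 18 | C=C1C(=O)O[C@@H]2[C@H]1CC(=O)[C@H](C)[C@@](O[Si](C)(C)C(C)(C)C)(CO[Si](C)(C)C(C)(C)C)[C@H]2OC(=O)CC(C)C | intermediate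
20 | diol: as 19 with C6–OH and C6–CH2OH | C=C1C(=O)O[C@@H]2[C@H]1CC(=O)[C@H](C)[C@@](O)(CO)[C@H]2OC(=O)CC(C)C | intermediate
21 | α-hydroxy aldehyde: as 20 with C6–CHO | C=C1C(=O)O[C@@H]2[C@H]1CC(=O)[C@H](C)[C@@](O)(C=O)[C@H]2OC(=O)CC(C)C | intermediate
22 | (Z)-1-bromoprop-1-ene | C/C=C\Br | starting material
23 | (Z)-allylic alcohol: C6–CH(OH)–CH=CH–CH3, C4 ketone (carbinol epimers) | C=C1C(=O)O[C@@H]2[C@H]1CC(=O)[C@H](C)[C@@](O)(C(O)/C=C\C)[C@H]2OC(=O)CC(C)C | intermediate
24 | triol: as 23 with C4–OH (upper face) | C=C1C(=O)O[C@@H]2[C@H]1C[C@@H](O)[C@H](C)[C@@](O)(C(O)/C=C\C)[C@H]2OC(=O)CC(C)C | intermediate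
25 | CNP0186412.2 | C=C1C(=O)O[C@@H]2[C@H]1C[C@@H](O)[C@H](C)[C@@](O)(C(=O)/C=C\C)[C@H]2OC(=O)CC(C)C | target

**Step count and risks**

Total step count: 18. Longest linear sequence: 16 (steps 1–3 and 6–18).

Steps most likely to fail:

1. Step 6. What may go wrong: at the crowded trisubstituted enol silane the carbenoid may be diverted into allylic C–H insertion, or the bulky chiral catalyst may discriminate the two alkene faces poorly. Fallback (auxiliary control with a small achiral catalyst): setting out from 2, transesterification with (R)-pantolactone (DMAP, toluene, reflux) would give (R)-pantolactonyl 4-acetoxy-3-oxobutanoate F1. Diazo transfer (p-ABSA, Et3N) would give its diazo derivative F2, and TBSOTf/Et3N the (Z)-enol silane F3. Decomposition of F3 with Rh2(O2CC7H15)4 in the presence of 8 should give pantolactonyl ester cycloadduct F4 by the same cyclopropanation/Cope sequence; the α-hydroxy-ester auxiliary controls the face of the carbenoid and the small carboxylate ligands leave room for the trisubstituted alkene (the mirror-image auxiliary is taken if it proves to be the matched one). Reduction with iBu2AlH as in step 7 removes auxiliary and acetate and comes back to the route at 11.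

2. Step 9. What may go wrong: oxygen transfer to the sterically easier upper face (anti to C1–OH and C5–CH3), or competing oxidation of the C3=C4 enol silane, if the vanadium alkoxide does not dominate. Fallback (reagent control): setting out from 11, Sharpless asymmetric epoxidation of the primary allylic alcohol (Ti(OiPr)4, D-(−)-diethyl tartrate, tBuOOH, 4 Å molecular sieves, CH2Cl2, −20 °C; the tartrate that the mnemonic assigns to this ring's lower face) followed by the same silyl shift would give α-silyloxy ketone with free hydroxymethyl group F5. Silylation of the primary alcohol (TBSCl, imidazole) then comes back to the route at 14.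

3. Step 16. What may go wrong: slow addition to the hindered α-hydroxy aldehyde (partly masked as hydrate or hemiacetal) and partial Z-to-E scrambling of the alkenyl metal species. Fallback: from 21, zinc-mediated addition of propyne (Zn(OTf)2, Et3N, toluene, 23 °C) would give propargylic alcohol F6. Semihydrogenation over Pd/CaCO3/Pb(OAc)2 (Lindlar catalyst) with quinoline (H2, 1 atm, EtOAc) should give the (Z)-alkene and comes back to the route at 23.

Further compounds
F1 | step 6 | (R)-pantolactonyl 4-acetoxy-3-oxobutanoate | CC(=O)OCC(=O)CC(=O)O[C@H]1C(=O)OCC1(C)C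
F2 | step 6 | (R)-pantolactonyl 4-acetoxy-2-diazo-3-oxobutanoate | CC(=O)OCC(=O)C(=[N+]=[N-])C(=O)O[C@H]1C(=O)OCC1(C)C
F3 | step 6 | (R)-pantolactonyl (Z)-4-acetoxy-3-(tert-butyldimethylsilyloxy)-2-diazobut-3-enoate | CC(=O)O/C=C(O[Si](C)(C)C(C)(C)C)/C(=[N+]=[N-])C(=O)O[C@H]1C(=O)OCC1(C)C
F4 | step 6 | pantolactonyl ester analogue of cycloadduct 10 | CC(=O)O[C@@H]1[C@H](C#C[Si](C)(C)C)C=C(O[Si](CC)(CC)CC)[C@H](C)C(C(=O)O[C@H]2C(=O)OCC2(C)C)=C1O[Si](C)(C)C(C)(C)C
F5 | step 9 | α-silyloxy ketone with free hydroxymethyl group (C6–OTBS, C6–CH2OH, C7 ketone, C1–OH) | O[C@@H]1[C@H](C#C[Si](C)(C)C)C=C(O[Si](CC)(CC)CC)[C@H](C)[C@@](O[Si](C)(C)C(C)(C)C)(CO)C1=O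
F6 | step 16 | propargylic alcohol (C6–CH(OH)–C≡C–CH3, carbinol epimers) | C=C1C(=O)O[C@@H]2[C@H]1CC(=O)[C@H](C)[C@@](O)(C(O)C#CC)[C@H]2OC(=O)CC(C)C
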